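## The problem

Target 25 is a 7,9'-epoxylignan. It is a tetrahydrofuran, numbered here O1, C2, C3, C4, C5 (the same numbers are used for these atoms in all open-chain intermediates). C2 carries a 3,4,5-trimethoxyphenyl group, C3 a hydroxymethyl group, C4 a 3-hydroxy-4,5-dimethoxybenzyl group, and C5 is an unsubstituted CH2. The configuration is (2R,3S,4S): aryl trans to hydroxymethyl, hydroxymethyl cis to benzyl.

The carbon skeleton is a 2,3-dibenzylbutane-1,4-diol whose two halves differ only in their aryl rings. The synthesis therefore has to tell apart the two primary oxygens (the one that becomes O1 and the one of the C3 arm) and the two rings, one of which is a phenol.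

Of the three contiguous stereocenters, C3 and C4 correspond to the trans pair of an α,β-dibenzyl-γ-butyrolactone, in which C4 directs C3 reliably. C2 is benzylic and can be set last under the control of C3, because a 2-aryl group prefers to lie trans to the C3 substituent.

Both rings are electron-rich and open to electrophilic halogenation, oxidation and Friedel–Crafts reactions, and the free phenol does not tolerate oxidants. The O1–C2 bond is a benzylic ether that ionises with acid and can be hydrogenolysed.

The enabling feature is that O1 links C5 to the benzylic C2, and C2 is the δ carbon counted from an oxygen on C5 (O–C5–C4–C3–C2). An oxygen radical on C5 reaches a C2–H bond through a six-membered transition state, whereas the benzylic CH2 on C4 is only in a 1,4 relationship. The ring can thus be closed at the end onto a plain benzylic C–H bond, with no functional group ever placed at C2.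

## Retrosynthesis

**25 from 24.** The last operation should be deprotection only. Diacetate 24 carries the phenol and the C3 hydroxymethyl as acetates. One mild methanolysis removes both without acid, so the benzylic ether and the stereocenters are not at risk.

**24 from 22 (O1–C2).** The ring is opened at O1–C2 to alcohol 22, an open chain with two stereocenters and no ring.
- Cutting C2–C3 or C3–C4 instead would build the ring by cycloaddition or radical cyclisation and would have to control two or three centers in one event.
- A polar O1–C2 closure would need an oxygen function at C2 that has to be installed and activated.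
- Here C2 stays a CH2 group until the last bond is made.

The forward reaction asks for three things, and the protecting groups of 22 are chosen to meet them:
- The alkoxy radical must arise only on the C5 oxygen, so that is the single free hydroxyl.
- The CH2 of the C3 arm is also a δ position. It carries an acetate, which deactivates its C–H bonds towards an electrophilic oxygen radical; an ether or silyl ether there would activate them.
- The phenol is an acetate, so that its ring is less prone to iodination and to capture of the C2 cation.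

**22 from 19 (protecting-group level).** Alcohol 19 has the C5 oxygen as a silyl ether, the C3 arm as a free primary alcohol and the phenol as a benzyl ether. Hydrogenolysis and double acetylation give 21 through 20, and fluoride then frees the C5 hydroxyl. All reductive steps thus come before the benzylic ether exists.

**19 from 15 (telling the ends apart).** Lactone 15 already holds the two oxygens in different states: its alkyl oxygen sits on C5, and its acyl carbon is the carbon of the C3 arm. Opening to the Weinreb amide releases the C5 hydroxyl, which is silylated at once (17). Reduction then brings the acyl carbon to the alcohol level (19). Direct reduction of 15 to the diol is shorter but gives two primary alcohols that cannot be distinguished.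

**15 from 13 and 14 (C2–C3).** The bond from C3 to the benzylic carbon that becomes C2 is cut, which leads to β-benzyl lactone 13 and commercial bromide 14. Alkylation of the lactone enolate anti to the C4 substituent is the standard way to the trans pair. The precursor has one stereocenter less.

**13 from 9 and 10 (C3–C4).** The bond between C4 and the CH2 that becomes C3 is cut. Alkylation of the auxiliary-bound enolate of 9 with bromoacetate 10 gives 11, and reductive release and lactonisation give 13. Catalytic routes to such lactones (carbene C–H insertion, asymmetric hydrogenation) are conceivable. The auxiliary is preferred because the sense of induction is predictable, the diastereomers are separable and both antipodes are commercial.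

**9 from 6 and 7; 6 from 2 and 3; 2 from 1.** Imide 9 is the amide of acid 6 with oxazolidinone 7. Acid 6 comes from aldehyde 2 and Meldrum's acid 3 by reductive two-carbon homologation, which needs no hydrogenation catalyst and therefore spares the benzyl ether. Aldehyde 2 is the benzyl ether of commercial phenol 1.

## Roads not taken

**Alternative 1:** The cut is at C2–C3 and at the bond from C4 to its benzylic CH2. In the forward step the lithiated dithiane A3, an acyl-anion equivalent for a C2 aryl ketone, adds to the β carbon of the enantiopure menthyloxy butenolide A2 anti to the alkoxy group. The lactone enolate is then benzylated in the same flask by the silyl-protected bromide A4, giving the all-trans lactone A1.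
- Merits: three components, two C–C bonds and both C3 and C4 are joined in one operation, with relative and absolute configuration relayed from one acetal center. The trans arrangement of A1 becomes the 3,4-cis ring of 25 because the acetal carbon ends as the exocyclic hydroxymethyl. After reduction, ring size alone decides which hydroxyl closes onto C2, so the two primary oxygens never need to be differentiated.
- Weak points: A1 contains no ring of 25. C2 arrives at the ketone level masked as a dithiane. It must be unmasked with thiophilic metal salts or oxidants next to two electron-rich rings, then reduced, and the ring closed in a separate acid step. The lactone and acetal must also be reduced and the silyl group removed, roughly five operations after A1. The less common antipode of the auxiliary is needed for this enantiomeric series.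
- Comparison: the assembly is shorter and the C–C bond formation is probably more robust than in the chosen plan. Against this, the chosen plan brings C2 in as a plain CH2 from commercial 14 and oxidises and closes it in one step (22 to 24). It pays for that with the steps (7 to 10) spent on singling out the C5 hydroxyl.

**Alternative 2:** The cut is at C2–C3 and C4–C5. CsF removes silicon from the α-chloro ether A7; the carbonyl ylide (C2–O1–C5) adds across the alkene of the γ-aryl butenolide A6 anti to its aryl group. This gives the cis-fused furofuranone A5 with the ring and all three ring stereocenters in place. The γ-aryl carbon is sacrificial: its benzylic lactone C–O bond is later hydrogenolysed to the C4 benzyl group, and the freed acid is reduced to the C3 hydroxymethyl.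
- Merits: this is the shortest route. The ring, two C–C bonds and three stereocenters form in one step, and cis fusion secures the 3,4-cis relation by construction.
- Weak points: A7 is a labile α-chloro ether of an electron-rich arene. Regio-, exo/endo- and facial selectivity of a non-stabilised ylide rest on one stereocenter. A6 must be obtained enantiomerically pure. The hydrogenolysis must cleave the lactone benzylic C–O bond of A5 but keep the O1–C2 benzylic ether.
- Comparison: this route is shorter. The chosen plan sets against it that each stereocenter comes from a reaction of predictable sense, and that the O1–C2 ether is formed after all reductive steps instead of having to survive them.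

**Alternative 3:** The cut is at C3–C4. Cp2TiCl (trivalent titanium, from Cp2TiCl2 and zinc) opens the terminal epoxide of the epoxy cinnamyl ether A9 to the C3 radical. This adds 5-exo to the cinnamyl double bond; the benzylic radical is reduced and protonated, giving A8, the silyl ether of 25.
- Merits: A8 is one deprotection from 25, the route is short, and no oxygen differentiation is needed. The usual kinetic preference of such 5-exo closures (2,3-trans, 3,4-cis) matches 25.
- Weak points: C3 and C4 both come from one radical cyclisation whose selectivity is a transition-state preference, not an enforced relationship, so a late diastereomer mixture must be expected. The absolute configuration depends on making the acid-sensitive benzylic epoxy ether A9 enantiopure at C2. More than two equivalents of the titanium reagent are consumed.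
- Comparison: this route is clearly shorter. The chosen plan offers instead that C3 and C4 are fixed before the ring exists, by two reactions with separable diastereomers, leaving only C2 to the key step. The cost is length.

Key step: step 11

## Route

Step 1
Reactants: 1 3-hydroxy-4,5-dimethoxybenzaldehyde
Product: 2 3-(benzyloxy)-4,5-dimethoxybenzaldehyde
Conditions: BnBr, K2CO3, DMF, rt
Reagents that add atoms: benzyl bromide, BrCc1ccccc1
Why: Williamson ether synthesis on the phenoxide; the benzyl ether should withstand the enolate, aluminium amide and hydride steps ahead and is later removed by neutral hydrogenolysis.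

Step 2
Reactants: 2 3-(benzyloxy)-4,5-dimethoxybenzaldehyde; 3 Meldrum's acid (2,2-dimethyl-1,3-dioxane-4,6-dione)
Product: 6 3-[3-(benzyloxy)-4,5-dimethoxyphenyl]propanoic acid, via arylidene Meldrum's acid 4 (not isolated), via benzyl Meldrum's acid 5 (not isolated)
Conditions: HCO2H/Et3N (5:2), 95–100 °C; then aq. HCl
Reagents that add atoms: none
Why: Reductive Knoevenagel homologation: condensation gives the arylidene, formate delivers hydride to its β carbon, and the benzyl Meldrum's acid is hydrolysed and decarboxylated in the hot medium; no hydrogenation catalyst is present, so the benzyl ether is not at risk.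

Step 3
Reactants: 6 3-[3-(benzyloxy)-4,5-dimethoxyphenyl]propanoic acid; 7 (R)-4-benzyl-1,3-oxazolidin-2-one
Product: 9 (R)-4-benzyl-3-{3-[3-(benzyloxy)-4,5-dimethoxyphenyl]propanoyl}-1,3-oxazolidin-2-one, via mixed pivalic anhydride 8 (not isolated)
Conditions: PivCl, Et3N, THF, −20 °C; then 7, LiCl, −20 °C to rt
Reagents that add atoms: none
Why: N-acylation of the oxazolidinone through the mixed anhydride with LiCl assistance, the standard loading of an Evans auxiliary.

Step 4
Reactants: 9 (R)-4-benzyl-3-{3-[3-(benzyloxy)-4,5-dimethoxyphenyl]propanoyl}-1,3-oxazolidin-2-one; 10 tert-butyl bromoacetate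
Product: 11 tert-butyl (3S)-4-[(4R)-4-benzyl-2-oxo-1,3-oxazolidin-3-yl]-3-[3-(benzyloxy)-4,5-dimethoxybenzyl]-4-oxobutanoate
Conditions: NaN(SiMe3)2, THF, −78 °C; then 10, −78 to −40 °C
Reagents that add atoms: none
Why: Evans asymmetric alkylation: the chelated Z sodium enolate is attacked on the face away from the benzyl group of the (R)-auxiliary, which sets the future C4 as S and forms the C3–C4 bond; the minor diastereomer is separable, so single-isomer material should be carried on.

Step 5
Reactants: 11 tert-butyl (3S)-4-[(4R)-4-benzyl-2-oxo-1,3-oxazolidin-3-yl]-3-[3-(benzyloxy)-4,5-dimethoxybenzyl]-4-oxobutanoate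
Product: 13 (S)-4-[3-(benzyloxy)-4,5-dimethoxybenzyl]oxolan-2-one, via hydroxy ester 12 (not isolated)
Conditions: LiBH4, MeOH (1 equiv), THF, 0 °C; aq. NH4Cl; crude: p-TsOH·H2O (cat.), toluene, 80 °C
Reagents that add atoms: none
Why: Reductive removal of the auxiliary (the imide carbonyl is far more electrophilic than the tert-butyl ester), then acid-catalysed lactonisation of the γ-hydroxy tert-butyl ester; the stereocenter is β to the carbonyl and cannot epimerise.

Step 6
Reactants: 13 (S)-4-[3-(benzyloxy)-4,5-dimethoxybenzyl]oxolan-2-one; 14 3,4,5-trimethoxybenzyl bromide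
Product: 15 (3S,4S)-4-[3-(benzyloxy)-4,5-dimethoxybenzyl]-3-(3,4,5-trimethoxybenzyl)oxolan-2-one
Conditions: LiN(iPr)2, THF, −78 °C; then 14, DMPU, −78 to −30 °C
Reagents that add atoms: none
Why: Lactone enolate alkylation; the bromide enters anti to the C4 benzyl group and should give the trans-α,β-dibenzyl lactone, which sets C3 (S) and forms the C2–C3 bond with C2 as an unfunctionalised benzylic CH2.

Step 7
Reactants: 15 (3S,4S)-4-[3-(benzyloxy)-4,5-dimethoxybenzyl]-3-(3,4,5-trimethoxybenzyl)oxolan-2-one
Product: 17 (2S,3S)-3-[3-(benzyloxy)-4,5-dimethoxybenzyl]-4-[(tert-butyldimethylsilyl)oxy]-N-methoxy-N-methyl-2-(3,4,5-trimethoxybenzyl)butanamide, via hydroxy Weinreb amide 16 (not isolated)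
Conditions: MeNH(OMe)·HCl, AlMe3, CH2Cl2, 0 °C to rt; potassium sodium tartrate work-up; crude: TBSCl, imidazole, DMF, 0 °C to rt
Reagents that add atoms: N,O-dimethylhydroxylamine hydrochloride, CNOC.Cl; tert-butyldimethylsilyl chloride, CC(C)(C)[Si](C)(C)Cl
Why: Weinreb aminolysis of the lactone with the aluminium amide frees the C5 hydroxyl and leaves the carbon of the C3 arm as an amide, which tells the two ends apart; silylation of the crude hydroxy amide blocks relactonisation.

Step 8
Reactants: 17 (2S,3S)-3-[3-(benzyloxy)-4,5-dimethoxybenzyl]-4-[(tert-butyldimethylsilyl)oxy]-N-methoxy-N-methyl-2-(3,4,5-trimethoxybenzyl)butanamide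
Product: 19 (2S,3S)-3-[3-(benzyloxy)-4,5-dimethoxybenzyl]-4-[(tert-butyldimethylsilyl)oxy]-2-(3,4,5-trimethoxybenzyl)butan-1-ol, via aldehyde 18 (not isolated)
Conditions: iBu2AlH, THF, −78 °C; potassium sodium tartrate work-up; crude: NaBH4, MeOH, 0 °C
Reagents that add atoms: none
Why: Weinreb amide reduction stops at the chelated hemiaminal and releases the aldehyde on work-up; immediate borohydride reduction should give the primary alcohol before the α stereocenter (C3) can epimerise.

Step 9
Reactants: 19 (2S,3S)-3-[3-(benzyloxy)-4,5-dimethoxybenzyl]-4-[(tert-butyldimethylsilyl)oxy]-2-(3,4,5-trimethoxybenzyl)butan-1-ol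
Product: 21 (2S,3S)-3-(3-acetoxy-4,5-dimethoxybenzyl)-4-[(tert-butyldimethylsilyl)oxy]-2-(3,4,5-trimethoxybenzyl)butyl acetate, via phenol alcohol 20 (not isolated)
Conditions: H2 (1 atm), Pd/C, EtOAc, rt; filter; Ac2O, pyridine, DMAP (cat.), CH2Cl2, 0 °C to rt
Reagents that add atoms: acetic anhydride, CC(=O)OC(C)=O
Why: Hydrogenolysis of the aryl benzyl ether (the silyl ether is stable in EtOAc), then acetylation of phenol and primary alcohol in one operation; both protecting groups wanted by the key step are installed together.

Step 10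
Reactants: 21 (2S,3S)-3-(3-acetoxy-4,5-dimethoxybenzyl)-4-[(tert-butyldimethylsilyl)oxy]-2-(3,4,5-trimethoxybenzyl)butyl acetate
Product: 22 (2S,3S)-4-acetoxy-2-(3-acetoxy-4,5-dimethoxybenzyl)-3-(3,4,5-trimethoxybenzyl)butan-1-ol
Conditions: HF·pyridine, pyridine, THF, 0 °C to rt
Reagents that add atoms: none
Why: Fluoride desilylation under buffered, weakly acidic conditions should cleave the primary silyl ether and leave both acetates; without base, acetyl migration to the new hydroxyl is disfavoured.

Step 11
Reactants: 22 (2S,3S)-4-acetoxy-2-(3-acetoxy-4,5-dimethoxybenzyl)-3-(3,4,5-trimethoxybenzyl)butan-1-ol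
Product: 24 [(2R,3S,4S)-4-(3-acetoxy-4,5-dimethoxybenzyl)-2-(3,4,5-trimethoxyphenyl)oxolan-3-yl]methyl acetate, via hypoiodite 23 (not isolated)
Conditions: PhI(OAc)2 (1.5 equiv, in portions), I2 (0.5 equiv), CH2Cl2, white LED irradiation, 20 °C
Reagents that add atoms: none
Why: Hypoiodite reaction (Suárez-type alkoxy-radical 1,5-hydrogen transfer with oxidative cycloetherification), the known route from 4-arylbutan-1-ols to 2-aryltetrahydrofurans. PhI(OAc)2 and I2 give acetyl hypoiodite, which turns the only free hydroxyl (on C5) into hypoiodite 23; light cleaves the O–I bond and the alkoxy radical takes a hydrogen from C2 through a six-membered transition state. The benzylic radical picks up iodine (or is oxidised directly), and the benzylic iodide or cation, stabilised by the trimethoxyphenyl ring, is captured by the regenerated C5 hydroxyl in a 5-exo-tet closure that forms O1–C2; the HI released is reoxidised, so iodine is needed only in substoichiometric amount. C2 is the new stereocenter and is controlled by C3: closure with the aryl group anti to the acetoxymethyl arm should give the 2,3-trans ether (2R), which is also the more stable epimer if the benzylic ether ionises reversibly. Site selectivity is needed among three C–H positions: the other benzylic CH2 is out of reach (1,4 relationship), and the second δ position, the CH2 of the C3 arm, is deactivated towards the electrophilic oxygen radical because it bears an acetate and not an ether. Chemoselectivity is needed against electrophilic iodination of the trimethoxyphenyl ring and Friedel–Crafts capture of the cation by the other ring: the phenol is acetylated, the medium is unpolar and free of strong acid, and the oxidant is added in portions under continuous irradiation so that acetyl hypoiodite does not accumulate. The product has no hydroxyl left and cannot re-enter the radical chain.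

Step 12
Reactants: 24 [(2R,3S,4S)-4-(3-acetoxy-4,5-dimethoxybenzyl)-2-(3,4,5-trimethoxyphenyl)oxolan-3-yl]methyl acetate
Product: 25 [(2R,3S,4S)-4-(3-hydroxy-4,5-dimethoxybenzyl)-2-(3,4,5-trimethoxyphenyl)oxolan-3-yl]methanol
Conditions: K2CO3 (cat.), MeOH, rt; aq. NH4Cl
Reagents that add atoms: none
Why: Base-catalysed methanolysis (transesterification) should remove the aryl and the alkyl acetate together; no acid is present and no stereocenter is enolisable, so the benzylic ether and the configuration are kept.

## Compound list

1 | 3-hydroxy-4,5-dimethoxybenzaldehyde | COc1cc(C=O)cc(O)c1OC | starting material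
2 | 3-(benzyloxy)-4,5-dimethoxybenzaldehyde | COc1cc(C=O)cc(OCc2ccccc2)c1OC | intermediate
3 | Meldrum's acid (2,2-dimethyl-1,3-dioxane-4,6-dione) | CC1(C)OC(=O)CC(=O)O1 | starting material
4 | 5-[3-(benzyloxy)-4,5-dimethoxybenzylidene]-2,2-dimethyl-1,3-dioxane-4,6-dione | COc1cc(C=C2C(=O)OC(C)(C)OC2=O)cc(OCc2ccccc2)c1OC | intermediate (not isolated)
5 | 5-[3-(benzyloxy)-4,5-dimethoxybenzyl]-2,2-dimethyl-1,3-dioxane-4,6-dione | COc1cc(CC2C(=O)OC(C)(C)OC2=O)cc(OCc2ccccc2)c1OC | intermediate (not isolated)
6 | 3-[3-(benzyloxy)-4,5-dimethoxyphenyl]propanoic acid | COc1cc(CCC(=O)O)cc(OCc2ccccc2)c1OC | intermediate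
7 | (R)-4-benzyl-1,3-oxazolidin-2-one | O=C1N[C@H](Cc2ccccc2)CO1 | starting material
8 | 3-[3-(benzyloxy)-4,5-dimethoxyphenyl]propanoic pivalic anhydride | COc1cc(CCC(=O)OC(=O)C(C)(C)C)cc(OCc2ccccc2)c1OC | intermediate (not isolated)
9 | (R)-4-benzyl-3-{3-[3-(benzyloxy)-4,5-dimethoxyphenyl]propanoyl}-1,3-oxazolidin-2-one | COc1cc(CCC(=O)N2C(=O)OC[C@H]2Cc2ccccc2)cc(OCc2ccccc2)c1OC | intermediate
10 | tert-butyl bromoacetate | CC(C)(C)OC(=O)CBr | starting material
11 | tert-butyl (3S)-4-[(4R)-4-benzyl-2-oxo-1,3-oxazolidin-3-yl]-3-[3-(benzyloxy)-4,5-dimethoxybenzyl]-4-oxobutanoate | COc1cc(C[C@@H](CC(=O)OC(C)(C)C)C(=O)N2C(=O)OC[C@H]2Cc2ccccc2)cc(OCc2ccccc2)c1OC | intermediate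
12 | tert-butyl (3S)-3-[3-(benzyloxy)-4,5-dimethoxybenzyl]-4-hydroxybutanoate | COc1cc(C[C@@H](CC(=O)OC(C)(C)C)CO)cc(OCc2ccccc2)c1OC | intermediate (not isolated)
13 | (S)-4-[3-(benzyloxy)-4,5-dimethoxybenzyl]oxolan-2-one | COc1cc(C[C@@H]2COC(=O)C2)cc(OCc2ccccc2)c1OC | intermediate
14 | 3,4,5-trimethoxybenzyl bromide | COc1cc(CBr)cc(OC)c1OC | starting material
15 | (3S,4S)-4-[3-(benzyloxy)-4,5-dimethoxybenzyl]-3-(3,4,5-trimethoxybenzyl)oxolan-2-one | COc1cc(C[C@@H]2COC(=O)[C@H]2Cc2cc(OC)c(OC)c(OC)c2)cc(OCc2ccccc2)c1OC | intermediate
16 | (2S,3S)-3-[3-(benzyloxy)-4,5-dimethoxybenzyl]-4-hydroxy-N-methoxy-N-methyl-2-(3,4,5-trimethoxybenzyl)butanamide | COc1cc(C[C@H](CO)[C@H](Cc2cc(OC)c(OC)c(OC)c2)C(=O)N(C)OC)cc(OCc2ccccc2)c1OC | intermediate (not isolated)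
17 | (2S,3S)-3-[3-(benzyloxy)-4,5-dimethoxybenzyl]-4-[(tert-butyldimethylsilyl)oxy]-N-methoxy-N-methyl-2-(3,4,5-trimethoxybenzyl)butanamide | COc1cc(C[C@H](CO[Si](C)(C)C(C)(C)C)[C@H](Cc2cc(OC)c(OC)c(OC)c2)C(=O)N(C)OC)cc(OCc2ccccc2)c1OC | intermediate
18 | (2S,3S)-3-[3-(benzyloxy)-4,5-dimethoxybenzyl]-4-[(tert-butyldimethylsilyl)oxy]-2-(3,4,5-trimethoxybenzyl)butanal | COc1cc(C[C@H](CO[Si](C)(C)C(C)(C)C)[C@H](Cc2cc(OC)c(OC)c(OC)c2)C=O)cc(OCc2ccccc2)c1OC | intermediate (not isolated)
19 | (2S,3S)-3-[3-(benzyloxy)-4,5-dimethoxybenzyl]-4-[(tert-butyldimethylsilyl)oxy]-2-(3,4,5-trimethoxybenzyl)butan-1-ol | COc1cc(C[C@H](CO[Si](C)(C)C(C)(C)C)[C@H](Cc2cc(OC)c(OC)c(OC)c2)CO)cc(OCc2ccccc2)c1OC | intermediate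
20 | (2S,3S)-4-[(tert-butyldimethylsilyl)oxy]-3-(3-hydroxy-4,5-dimethoxybenzyl)-2-(3,4,5-trimethoxybenzyl)butan-1-ol | COc1cc(C[C@H](CO[Si](C)(C)C(C)(C)C)[C@H](Cc2cc(OC)c(OC)c(OC)c2)CO)cc(O)c1OC | intermediate (not isolated)
21 | (2S,3S)-3-(3-acetoxy-4,5-dimethoxybenzyl)-4-[(tert-butyldimethylsilyl)oxy]-2-(3,4,5-trimethoxybenzyl)butyl acetate | COc1cc(C[C@H](CO[Si](C)(C)C(C)(C)C)[C@H](Cc2cc(OC)c(OC)c(OC)c2)COC(C)=O)cc(OC(C)=O)c1OC | intermediate
22 | (2S,3S)-4-acetoxy-2-(3-acetoxy-4,5-dimethoxybenzyl)-3-(3,4,5-trimethoxybenzyl)butan-1-ol | COc1cc(C[C@H](CO)[C@H](Cc2cc(OC)c(OC)c(OC)c2)COC(C)=O)cc(OC(C)=O)c1OC | intermediate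
23 | (2S,3S)-4-acetoxy-2-(3-acetoxy-4,5-dimethoxybenzyl)-3-(3,4,5-trimethoxybenzyl)butyl hypoiodite | COc1cc(C[C@H](COI)[C@H](Cc2cc(OC)c(OC)c(OC)c2)COC(C)=O)cc(OC(C)=O)c1OC | intermediate (not isolated)
24 | [(2R,3S,4S)-4-(3-acetoxy-4,5-dimethoxybenzyl)-2-(3,4,5-trimethoxyphenyl)oxolan-3-yl]methyl acetate | COc1cc(C[C@@H]2CO[C@@H](c3cc(OC)c(OC)c(OC)c3)[C@@H]2COC(C)=O)cc(OC(C)=O)c1OC | intermediate
25 | [(2R,3S,4S)-4-(3-hydroxy-4,5-dimethoxybenzyl)-2-(3,4,5-trimethoxyphenyl)oxolan-3-yl]methanol | COc1cc(C[C@@H]2CO[C@@H](c3cc(OC)c(OC)c(OC)c3)[C@@H]2CO)cc(O)c1OC | target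

## Step count and risk

Total step count: 12. Longest linear sequence: 12 steps (from 1; compounds 3, 7, 10 and 14 are commercial and enter along the way).

Steps least certain to work:

**Step 11 (key step).** The most likely failure is electrophilic iodination of the trimethoxyphenyl ring by acetyl hypoiodite, which competes with formation and photolysis of the hypoiodite. A second one is capture of the C2 cation by the neighbouring aryl ring (tetralin formation) instead of by the hydroxyl. Both follow from the electron-rich rings and cannot be removed completely by the measures built into the step.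

Fallback: a polar closure from a C2-oxygenated intermediate, leaving the route at 13 and returning at 25.
- The lithium enolate of 13 (LiN(iPr)2, THF, −78 °C) is added to 3,4,5-trimethoxybenzaldehyde. This should give the trans aldol lactone (3R,4S)-4-[3-(benzyloxy)-4,5-dimethoxybenzyl]-3-[hydroxy(3,4,5-trimethoxyphenyl)methyl]oxolan-2-one F1, as both carbinol epimers.
- LiAlH4 in THF reduces it to the triol (2S,3S)-2-[3-(benzyloxy)-4,5-dimethoxybenzyl]-3-[hydroxy(3,4,5-trimethoxyphenyl)methyl]butane-1,4-diol F2.
- Camphorsulfonic acid in CH2Cl2 ionises the benzylic alcohol. Only the C5 hydroxyl can close a five-membered ring, and the aryl group should settle trans to the hydroxymethyl, giving the benzyl ether [(2R,3S,4S)-4-[3-(benzyloxy)-4,5-dimethoxybenzyl]-2-(3,4,5-trimethoxyphenyl)oxolan-3-yl]methanol F3.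
- Brief hydrogenolysis (H2, Pd/C, EtOAc) gives 25.

**Step 7.** The hydroxy amide 16 may relactonise to 15 during work-up or before silylation is complete, because the amide is a good acyl donor towards a γ-hydroxyl.

Fallback: hydrolytic opening, from 15 back to the route at 19 (this also bypasses the aldehyde of step 8).
- KOH in aqueous THF/MeOH gives the potassium salt potassium (2S,3S)-3-[3-(benzyloxy)-4,5-dimethoxybenzyl]-4-hydroxy-2-(3,4,5-trimethoxybenzyl)butanoate F4.
- Excess TBSCl and imidazole in DMF silylate both oxygens to the silyl ester silyl ether F5.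
- K2CO3 in aqueous MeOH/THF cleaves only the silyl ester, giving (2S,3S)-3-[3-(benzyloxy)-4,5-dimethoxybenzyl]-4-[(tert-butyldimethylsilyl)oxy]-2-(3,4,5-trimethoxybenzyl)butanoic acid F6.
- BH3·SMe2 in THF reduces the acid to 19.

**Step 5.** Hydride may attack the ring carbonyl of the oxazolidinone (endocyclic cleavage) instead of the imide carbonyl, or the tert-butyl ester may be partly reduced; both become more likely with the α-branched acyl group.

Fallback: hydrolytic removal of the auxiliary, from 11 back to the route at 12. LiOH/H2O2 in aqueous THF at 0 °C gives (2S)-2-[3-(benzyloxy)-4,5-dimethoxybenzyl]-4-(tert-butoxy)-4-oxobutanoic acid F7. BH3·SMe2 reduces the free acid selectively in the presence of the tert-butyl ester to hydroxy ester 12, which is lactonised as in step 5.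

**Step 10.** The acetyl group of the C3 arm may migrate to the freed C5 oxygen, or the aryl acetate may be lost. Migration would move the radical site to the wrong oxygen and lead, in step 11, to the constitutional isomer with the two aryl groups exchanged.

Fallback: pivalates in place of acetates, from 19 back to the route at 25.
- Hydrogenolysis as in step 9 gives 20, and PivCl, pyridine and DMAP give the dipivalate (2S,3S)-4-[(tert-butyldimethylsilyl)oxy]-3-[3,4-dimethoxy-5-(pivaloyloxy)benzyl]-2-(3,4,5-trimethoxybenzyl)butyl pivalate F8.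
- HF·pyridine gives the alcohol F9, whose hindered esters do not migrate readily.
- The conditions of step 11, through hypoiodite F10, give the tetrahydrofuran dipivalate F11.
- LiAlH4 in THF at 0 °C removes both pivalates and gives 25.

## Further compounds

F1 | step 11 | (3R,4S)-4-[3-(benzyloxy)-4,5-dimethoxybenzyl]-3-[hydroxy(3,4,5-trimethoxyphenyl)methyl]oxolan-2-one (both carbinol epimers) | COc1cc(C[C@@H]2COC(=O)[C@H]2C(O)c2cc(OC)c(OC)c(OC)c2)cc(OCc2ccccc2)c1OC
F2 | step 11 | (2S,3S)-2-[3-(benzyloxy)-4,5-dimethoxybenzyl]-3-[hydroxy(3,4,5-trimethoxyphenyl)methyl]butane-1,4-diol (both carbinol epimers) | COc1cc(C[C@H](CO)[C@@H](CO)C(O)c2cc(OC)c(OC)c(OC)c2)cc(OCc2ccccc2)c1OC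
F3 | step 11 | [(2R,3S,4S)-4-[3-(benzyloxy)-4,5-dimethoxybenzyl]-2-(3,4,5-trimethoxyphenyl)oxolan-3-yl]methanol | COc1cc(C[C@@H]2CO[C@@H](c3cc(OC)c(OC)c(OC)c3)[C@@H]2CO)cc(OCc3ccccc3)c1OC
F4 | step 7 | potassium (2S,3S)-3-[3-(benzyloxy)-4,5-dimethoxybenzyl]-4-hydroxy-2-(3,4,5-trimethoxybenzyl)butanoate | COc1cc(C[C@H](CO)[C@H](Cc2cc(OC)c(OC)c(OC)c2)C(=O)[O-])cc(OCc2ccccc2)c1OC.[K+]
F5 | step 7 | tert-butyldimethylsilyl (2S,3S)-3-[3-(benzyloxy)-4,5-dimethoxybenzyl]-4-[(tert-butyldimethylsilyl)oxy]-2-(3,4,5-trimethoxybenzyl)butanoate | COc1cc(C[C@H](CO[Si](C)(C)C(C)(C)C)[C@H](Cc2cc(OC)c(OC)c(OC)c2)C(=O)O[Si](C)(C)C(C)(C)C)cc(OCc2ccccc2)c1OC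
F6 | step 7 | (2S,3S)-3-[3-(benzyloxy)-4,5-dimethoxybenzyl]-4-[(tert-butyldimethylsilyl)oxy]-2-(3,4,5-trimethoxybenzyl)butanoic acid | COc1cc(C[C@H](CO[Si](C)(C)C(C)(C)C)[C@H](Cc2cc(OC)c(OC)c(OC)c2)C(=O)O)cc(OCc2ccccc2)c1OC
F7 | step 5 | (2S)-2-[3-(benzyloxy)-4,5-dimethoxybenzyl]-4-(tert-butoxy)-4-oxobutanoic acid | COc1cc(C[C@@H](CC(=O)OC(C)(C)C)C(=O)O)cc(OCc2ccccc2)c1OC
F8 | step 10 | (2S,3S)-4-[(tert-butyldimethylsilyl)oxy]-3-[3,4-dimethoxy-5-(pivaloyloxy)benzyl]-2-(3,4,5-trimethoxybenzyl)butyl pivalate | COc1cc(C[C@H](CO[Si](C)(C)C(C)(C)C)[C@H](Cc2cc(OC)c(OC)c(OC)c2)COC(=O)C(C)(C)C)cc(OC(=O)C(C)(C)C)c1OC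
F9 | step 10 | (2S,3S)-3-[3,4-dimethoxy-5-(pivaloyloxy)benzyl]-4-hydroxy-2-(3,4,5-trimethoxybenzyl)butyl pivalate | COc1cc(C[C@H](CO)[C@H](Cc2cc(OC)c(OC)c(OC)c2)COC(=O)C(C)(C)C)cc(OC(=O)C(C)(C)C)c1OC
F10 | step 10 | hypoiodite of F9 | COc1cc(C[C@H](COI)[C@H](Cc2cc(OC)c(OC)c(OC)c2)COC(=O)C(C)(C)C)cc(OC(=O)C(C)(C)C)c1OC
F11 | step 10 | [(2R,3S,4S)-4-[3,4-dimethoxy-5-(pivaloyloxy)benzyl]-2-(3,4,5-trimethoxyphenyl)oxolan-3-yl]methyl pivalate | COc1cc(C[C@@H]2CO[C@@H](c3cc(OC)c(OC)c(OC)c3)[C@@H]2COC(=O)C(C)(C)C)cc(OC(=O)C(C)(C)C)c1OC
A1 | alternative 1 | all-trans 3-[3,4-dimethoxy-5-(triisopropylsilyloxy)benzyl]-5-[(1S,2R,5S)-menthyloxy]-4-[2-(3,4,5-trimethoxyphenyl)-1,3-dithian-2-yl]oxolan-2-one | O=C1O[C@H](O[C@H]2C[C@@H](C)CC[C@@H]2C(C)C)[C@@H](C2(c3cc(OC)c(OC)c(OC)c3)SCCCS2)[C@@H]1Cc1cc(OC)c(OC)c(O[Si](C(C)C)(C(C)C)C(C)C)c1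
A2 | alternative 1 | (5S)-5-[(1S,2R,5S)-menthyloxy]furan-2(5H)-one | O=C1O[C@H](O[C@H]2C[C@@H](C)CC[C@@H]2C(C)C)C=C1
A3 | alternative 1 | 2-(3,4,5-trimethoxyphenyl)-1,3-dithiane | COc1cc(C2SCCCS2)cc(OC)c1OC
A4 | alternative 1 | 5-(bromomethyl)-1,2-dimethoxy-3-[(triisopropylsilyl)oxy]benzene | COc1cc(CBr)cc(O[Si](C(C)C)(C(C)C)C(C)C)c1OC
A5 | alternative 2 | cis-fused furofuranone (tetrahydrofuran fused to γ-lactone), both aryl groups exo, phenol as benzyl ether | COc1cc([C@H]3[C@@H]2CO[C@@H](c4cc(OC)c(OC)c(OC)c4)[C@@H]2C(=O)O3)cc(OCc4ccccc4)c1OC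
A6 | alternative 2 | (R)-5-[3-(benzyloxy)-4,5-dimethoxyphenyl]furan-2(5H)-one | COc1cc([C@H]2C=CC(=O)O2)cc(OCc3ccccc3)c1OC
A7 | alternative 2 | 5-{chloro[(trimethylsilyl)methoxy]methyl}-1,2,3-trimethoxybenzene (racemic) | COc1cc(C(Cl)OC[Si](C)(C)C)cc(OC)c1OC
A8 | alternative 3 | [(2R,3S,4S)-4-{3-[(tert-butyldimethylsilyl)oxy]-4,5-dimethoxybenzyl}-2-(3,4,5-trimethoxyphenyl)oxolan-3-yl]methanol | COc1cc(C[C@@H]2CO[C@@H](c3cc(OC)c(OC)c(OC)c3)[C@@H]2CO)cc(O[Si](C)(C)C(C)(C)C)c1OC
A9 | alternative 3 | (E)-cinnamyl ether of (S)-oxiran-2-yl(3,4,5-trimethoxyphenyl)methanol, aryl of the cinnamyl part 3-[(tert-butyldimethylsilyl)oxy]-4,5-dimethoxyphenyl, epoxide carbon of either configuration | COc1cc(/C=C/CO[C@@H](c2cc(OC)c(OC)c(OC)c2)C2CO2)cc(O[Si](C)(C)C(C)(C)C)c1OC
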